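The leftover points first to the reagent: at 15.0 h the maple run still holds 42.2% left-handed substrate, more than the 38.0% of the cedar run, though maple was charged with 28 mM of each hand against 7 mM.

| flask | left-handed substrate | right-handed substrate | gas | remark | time |
|---|---|---|---|---|---|
| cedar | 7 mM | 7 mM | 2.7 mM (held) | run made earlier |  |
| maple | 28 mM | 28 mM | 2.7 mM (held) | run made earlier |  |
| flask | 14 mM | 14 mM | 2.7 mM (held) |  | 15 h |

- cedar (time / h: left-handed product / %, left-handed substrate / %): 1.33: 0.5, 49.0; 4.00: 1.8, 48.8; 8.00: 3.8, 43.9; 10.0: 7.8, 41.5; 15.0: 11.8, 38.0
- maple (time / h: left-handed product / %, left-handed substrate / %): 3.00: 2.1, 47.9; 6.00: 3.1, 47.8; 10.0: 5.3, 42.8; 12.0: 7.6, 43.3; 15.0: 7.3, 42.2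

(each reading ± 1 percentage point)

- reagent is single-handed; left-handed substrate and right-handed substrate are mirror images of each other, charged as a racemate, each of them at the stated concentration
- at the start none of reagent is dissolved
- reactions considered so far: reagent + right-handed substrate -> right-handed product; gas <-> reagent; left-handed product <-> right-handed product; left-handed substrate <-> right-handed substrate; reagent + left-handed substrate -> left-handed product
- the handed part of reagent does not stay in what it makes, so the products of the two hands are mirror images too

* left-handed product at 15 h, in percent of the left-handed substrate and right-handed substrate together charged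
* the change that raises the amount of left-handed product at 15 h, in percent of the left-handed substrate and right-handed substrate together charged most ("none" if none brings more than 2 percentage points) (Wednesday's / Saturday's / none)
* amount of left-handed product at 15 h, in percent of the left-handed substrate and right-handed substrate together charged, after Saturday's

None of the reagent is charged, so each mole of it enters from the gas, at a rate proportional to the gap between saturation and dissolved reagent, and in a quasi-steady state it passes on into a product. Product in percent at a fixed time then follows dissolved reagent. The final left-handed product readings, 11.8% in cedar and 7.3% in maple, stand in the ratio 1.62, and this reading, with the scatter of 1 percentage point in each value, gives a half-reagent concentration of 27.1 mM: the substrate concentration, per hand, at which dissolved reagent stands at half of saturation. The books of the flask, as charged, then close: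

| Ledger entry | Reagent |
|---|---|
| Saturation | 2.7 mM |
| Standing dissolved | 1.78 mM |
| Gap, passing on to products | 0.920 mM |

This reckoning gives 9.79% left-handed product in the flask. Saturday's doubles every row, giving 19.6%. Wednesday's doubles the half-reagent concentration and gains 2 points, against a margin of 2 points.

The forecast gives 10%, names Saturday's, and puts that change at 18.3%, less than this reckoning's 19.6%, on the ground: “Doubling saturation doubles reagent, so first-order depletion gives about 18%”.

The flask gives 9.65%. Saturday's gains 8.1 points, reaching 17.8%, and Wednesday's gains 2.6 points, so the best change is Saturday's.

    reagent + right-handed substrate → right-handed product (k = 4.30 M⁻¹ h⁻¹)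
    gas ⇌ reagent, rate k2*(csat - [reagent]) (kL = 0.310 h⁻¹)
    left-handed product ⇌ right-handed product (k = 0.0280 h⁻¹)
    left-handed substrate ⇌ right-handed substrate (k = 0.0250 h⁻¹)
    reagent + left-handed substrate → left-handed product (k = 11.0 M⁻¹ h⁻¹)

At 15.0 h the flask makes reagent 1.03 times as fast as it uses it, and the half-reagent concentration, applied to the 11.9 mM of substrate then left per hand on average, reckons dissolved reagent at 1.88 mM where it stands at 1.70 mM. The same charge left until 60.0 h, holding 20.1% left-handed and 25.6% right-handed substrate, reckons to 2.18 mM and stands at 2.06 mM.

The runs come from a simulation with constants of no real substance, and the scatter is random.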